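**Strategy.** Each flavan-3,4-diol half is built open-chain, and its pyran ring (ring C) is closed last at the aryl ether bond O1–C8a, never at the epimerisable benzylic C2. A syn-glycolate aldol sets C2/C3. One β-hydroxy ketone then diverges by 1,3-syn or 1,3-anti reduction to the two C4 epimers. The key step is an intramolecular SNAr: the C2 alkoxide of a (2-fluoro-3,4-dibenzyloxyphenyl)propane-1,3-diol displaces fluoride at C8a, giving the 2,3-cis-3,4-trans chroman with all three stereocentres untouched. It exploits the A-ring carbon C8a, ortho to both the C4-bearing C4a and the C8 oxygen, as the electrophilic site. C6 bromination, Suzuki union and hydrogenolysis finish the route.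

Key step: step 7

Assumption: the 6,6'-biaryl bond has only two ortho substituents (the C7 oxygens) and is taken as freely rotating, so no axial stereochemistry needs control. Flavan atom labels (O1, C2, C3, C4, C4a, C5–C8, C8a) are also used for the same atoms in open-chain intermediates.

**Step 1**
Reactants: 1 3-fluorocatechol
Product: 2 1,2-bis(benzyloxy)-3-fluorobenzene
Conditions: BnBr (2.3 equiv), K2CO3, DMF, 60 °C, under N2
Reagents that add atoms: benzyl bromide, BrCc1ccccc1
Why: Williamson etherification of both phenols gives benzyl ethers that are stable to base and organolithiums and are removed together in the last step; no stereocentre is involved.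

**Step 2**
Reactants: 3 (S)-4-benzyloxazolidin-2-one; 4 benzyloxyacetyl chloride
Product: 5 (4S)-4-benzyl-3-[2-(benzyloxy)acetyl]-1,3-oxazolidin-2-one
Conditions: n-BuLi, THF, −78 °C; then 4, −78 to 0 °C
Reagents that add atoms: none
Why: N-acylation of the lithiated oxazolidinone installs the glycolate unit whose benzyl ether becomes the O3 protecting group; the auxiliary stereocentre is untouched.

**Step 3**
Reactants: 5 N-(benzyloxyacetyl)oxazolidinone; 6 4-(benzyloxy)benzaldehyde
Product: 8 (4S)-4-benzyl-3-[(2S,3R)-2-(benzyloxy)-3-[4-(benzyloxy)phenyl]-3-hydroxypropanoyl]-1,3-oxazolidin-2-one, via dibutylboron Z-enolate 7 (not isolated)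
Conditions: Bu2BOTf, Et3N, CH2Cl2, −78 to 0 °C; then 6, −78 to 0 °C; pH 7 buffer, MeOH, H2O2, 0 °C
Reagents that add atoms: none
Why: Evans syn-glycolate aldol reaction, in which the Z-boron enolate reacts through a closed Zimmerman–Traxler chair with one enolate face blocked by the auxiliary benzyl group, should give the (2S,3R) syn adduct; this fixes C3 and C2 of both flavan units and leaves O2 free and O3 benzylated.

**Step 4**
Reactants: 8 aldol adduct
Product: 9 (2S,3R)-2-(benzyloxy)-3-[4-(benzyloxy)phenyl]-3-hydroxy-N-methoxy-N-methylpropanamide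
Conditions: MeONHMe·HCl, AlMe3, CH2Cl2, −10 to 0 °C; aq. potassium sodium tartrate (KNaC4H4O6)
Reagents that add atoms: N,O-dimethylhydroxylamine hydrochloride, CNOC.Cl
Why: Weinreb amide formation by aminolysis of the N-acyl oxazolidinone with the aluminium amide, assisted by the aluminium alkoxide of the β-hydroxyl, cleaves the auxiliary without touching either stereocentre.

**Step 5**
Reactants: 2 1,2-bis(benzyloxy)-3-fluorobenzene; 9 Weinreb amide
Product: 11 (2S,3R)-2-(benzyloxy)-1-[3,4-bis(benzyloxy)-2-fluorophenyl]-3-[4-(benzyloxy)phenyl]-3-hydroxypropan-1-one, via aryllithium 10 (not isolated)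
Conditions: 2 (2.5 equiv), n-BuLi (2.4 equiv), THF, −78 °C; then 9 (1 equiv), −78 to −50 °C; aq. NH4Cl
Reagents that add atoms: none
Why: Fluorine-directed ortho-lithiation (the C–H next to fluorine is the most acidic ring position of 1-fluoro-2,3-dialkoxybenzenes) followed by Weinreb ketone synthesis, whose chelated tetrahedral adduct prevents over-addition and retro-aldol cleavage; one equivalent of 10 is consumed by the hydroxyl and returns as 2, and −78 °C keeps the ortho-fluoroaryllithium from losing LiF.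

**Step 6**
Reactants: 11 β-hydroxy ketone
Product: 13 (1S,2S,3R)-2-(benzyloxy)-1-[3,4-bis(benzyloxy)-2-fluorophenyl]-3-[4-(benzyloxy)phenyl]propane-1,3-diol, via diethylboron chelate 12 (not isolated)
Conditions: Et2BOMe, THF/MeOH (4:1), −78 °C; NaBH4, −78 to −40 °C; AcOH; MeOH co-evaporation
Reagents that add atoms: none
Why: Narasaka–Prasad reduction, in which external hydride attacks the half-chair boron chelate axially and anti to the C3–O bond (the polar Felkin–Anh sense reinforces it), should set C4 as S in a 1,3-syn relationship to the C2 carbinol (all-syn triol array).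

**Step 7**
Reactants: 13 syn,syn-diol
Product: 14 (2R,3R,4S)-3,7,8-tris(benzyloxy)-2-[4-(benzyloxy)phenyl]-3,4-dihydro-2H-chromen-4-ol
Conditions: KN(SiMe3)2 (2.3 equiv), 18-crown-6, THF, 0 to 60 °C
Reagents that add atoms: none
Why: Deprotonation gives the potassium alkoxide at C2, which attacks the fluorine-bearing C8a in an addition–elimination (or concerted) nucleophilic aromatic substitution and expels fluoride, forming the O1–C8a aryl ether. The closest known reaction type is the intramolecular SNAr of a tethered secondary alkoxide on an alkoxy-substituted, otherwise unactivated fluoroarene, as used to close the pyran ring of 2,3-cis-flavan-3-ols. Ring C (the dihydropyran) closes in a 6-exo-trig mode, the displaced C–F bond lying outside the new ring. No stereocentre is created: C2, C3 and C4 were set in steps 3 and 6 and none of their bonds is broken, so the 2,3-cis-3,4-trans array is carried over with retention, which a closure at the benzylic C2 could not guarantee. The step needs site selectivity among three oxygens and two ortho carbons: O3 is benzylated, the O4 alkoxide could only form a four-membered ring, and fluorine marks C8a rather than C5 as the only electrophilic carbon. The potassium counter-ion with 18-crown-6 supplies the unencumbered alkoxide needed for a ring that the ortho C8 oxygen deactivates.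

**Step 8**
Reactants: 14 2,3-cis-3,4-trans chroman
Product: 15 (2R,3R,4S)-3,7,8-tris(benzyloxy)-2-[4-(benzyloxy)phenyl]-6-bromo-3,4-dihydro-2H-chromen-4-ol
Conditions: NBS (1.05 equiv), DMF, −20 to 0 °C, dark
Reagents that add atoms: N-bromosuccinimide, O=C1CCC(=O)N1Br
Why: Electrophilic aromatic bromination should go to C6, which is para to O1 and ortho to the 7-benzyloxy group (the reactive site of a 4-alkyl-1,2,3-trialkoxybenzene), whereas C5 is only para to the twisted central 8-benzyloxy group and the mono-oxygenated B ring is far less nucleophilic.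

**Step 9**
Reactants: 11 β-hydroxy ketone
Product: 17 (1R,2S,3R)-2-(benzyloxy)-1-[3,4-bis(benzyloxy)-2-fluorophenyl]-3-[4-(benzyloxy)phenyl]propane-1,3-diol, via alkoxydiacetoxyborohydride 16 (not isolated)
Conditions: Me4NBH(OAc)3 (5 equiv), MeCN/AcOH (1:1), −30 to 0 °C
Reagents that add atoms: none
Why: Evans–Saksena reduction, in which the C2 hydroxyl exchanges onto boron and hydride is delivered intramolecularly through a chair transition state, should give the 1,3-anti diol and set C4 as R.

**Step 10**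
Reactants: 17 syn,anti-diol
Product: 18 (2R,3R,4R)-3,7,8-tris(benzyloxy)-2-[4-(benzyloxy)phenyl]-3,4-dihydro-2H-chromen-4-ol
Conditions: KN(SiMe3)2 (2.3 equiv), 18-crown-6, THF, 0 to 60 °C
Reagents that add atoms: none
Why: The same intramolecular SNAr as in step 7 (6-exo closure of ring C by the C2 alkoxide at C8a) proceeds with retention at C2, C3 and C4 and should give the all-cis chroman.

**Step 11**
Reactants: 18 all-cis chroman
Product: 19 (2R,3R,4R)-3,7,8-tris(benzyloxy)-2-[4-(benzyloxy)phenyl]-6-bromo-3,4-dihydro-2H-chromen-4-ol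
Conditions: NBS (1.05 equiv), DMF, −20 to 0 °C, dark
Reagents that add atoms: N-bromosuccinimide, O=C1CCC(=O)N1Br
Why: Electrophilic aromatic bromination at C6 for the same electronic reasons as in step 8; no stereocentre is involved.

**Step 12**
Reactants: 19 all-cis 6-bromochroman; 15 3,4-trans 6-bromochroman
Product: 21 (2R,2'R,3R,3'R,4R,4'S)-3,3',7,7',8,8'-hexakis(benzyloxy)-2,2'-bis[4-(benzyloxy)phenyl]-3,3',4,4'-tetrahydro-2H,2'H-[6,6'-bichromene]-4,4'-diol, via pinacol boronate 20 (not isolated)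
Conditions: B2pin2, Pd(OAc)2 (4 mol %), SPhos (8 mol %), KOAc, 1,4-dioxane, 90 °C; then 15, aq. K3PO4, 90 °C
Reagents that add atoms: none
Why: Miyaura borylation of 19 followed in the same pot by Suzuki–Miyaura cross-coupling with 15; the bulky electron-rich biarylphosphine supports oxidative addition and transmetalation of the electron-rich ortho-alkoxy partners, the free C4 alcohols are tolerated, and the new biaryl axis is not a stereogenic element.

**Step 13**
Reactants: 21 octabenzyl biflavanoid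
Product: 22 (2R,2'R,3R,3'R,4R,4'S)-2,2'-bis(4-hydroxyphenyl)-3,3',4,4'-tetrahydro-2H,2'H-[6,6'-bichromene]-3,3',4,4',7,7',8,8'-octol (target)
Conditions: H2 (1 atm), Pd(OH)2/C, THF/MeOH (1:1), rt; filtration under Ar
Reagents that add atoms: none
Why: Catalytic hydrogenolysis cleaves the six aryl benzyl ethers and the two secondary alkyl benzyl ethers under neutral conditions, under which the benzylic C4 carbinols and the C2–O1 bonds should not ionise and should therefore persist; no stereocentre is touched.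

**Compound list**

1 | 3-fluorocatechol (3-fluorobenzene-1,2-diol) | Oc1cccc(F)c1O | starting material
2 | 1,2-bis(benzyloxy)-3-fluorobenzene | Fc1cccc(OCc2ccccc2)c1OCc1ccccc1 | intermediate
3 | (S)-4-benzyloxazolidin-2-one | O=C1N[C@@H](Cc2ccccc2)CO1 | starting material
4 | benzyloxyacetyl chloride | O=C(Cl)COCc1ccccc1 | starting material
5 | (4S)-4-benzyl-3-[2-(benzyloxy)acetyl]-1,3-oxazolidin-2-one | O=C1OC[C@H](Cc2ccccc2)N1C(=O)COCc1ccccc1 | intermediate
6 | 4-(benzyloxy)benzaldehyde | O=Cc1ccc(OCc2ccccc2)cc1 | starting material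
7 | (4S)-4-benzyl-3-[(Z)-2-(benzyloxy)-1-(dibutylboranyloxy)ethenyl]-1,3-oxazolidin-2-one (boron enolate, not isolated) | CCCCB(CCCC)O/C(=C\OCc1ccccc1)N1[C@@H](Cc2ccccc2)COC1=O | intermediate
8 | (4S)-4-benzyl-3-[(2S,3R)-2-(benzyloxy)-3-[4-(benzyloxy)phenyl]-3-hydroxypropanoyl]-1,3-oxazolidin-2-one (syn aldol adduct) | O=C1OC[C@H](Cc2ccccc2)N1C(=O)[C@@H](OCc1ccccc1)[C@H](O)c1ccc(OCc2ccccc2)cc1 | intermediate
9 | (2S,3R)-2-(benzyloxy)-3-[4-(benzyloxy)phenyl]-3-hydroxy-N-methoxy-N-methylpropanamide | CON(C)C(=O)[C@@H](OCc1ccccc1)[C@H](O)c1ccc(OCc2ccccc2)cc1 | intermediate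
10 | [3,4-bis(benzyloxy)-2-fluorophenyl]lithium (not isolated) | [Li]c1ccc(OCc2ccccc2)c(OCc2ccccc2)c1F | intermediate
11 | (2S,3R)-2-(benzyloxy)-1-[3,4-bis(benzyloxy)-2-fluorophenyl]-3-[4-(benzyloxy)phenyl]-3-hydroxypropan-1-one | Fc1c(OCc2ccccc2)c(OCc2ccccc2)ccc1C(=O)[C@@H](OCc1ccccc1)[C@H](O)c1ccc(OCc2ccccc2)cc1 | intermediate
12 | six-membered diethylboron chelate of 11 between the C2 oxygen and the ketone oxygen (not isolated) | CC[B-]1(CC)O[C@H](c2ccc(OCc3ccccc3)cc2)[C@H](OCc2ccccc2)C(c2ccc(OCc3ccccc3)c(OCc3ccccc3)c2F)=[O+]1 | intermediate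
13 | (1S,2S,3R)-2-(benzyloxy)-1-[3,4-bis(benzyloxy)-2-fluorophenyl]-3-[4-(benzyloxy)phenyl]propane-1,3-diol (all-syn triol array) | Fc1c(OCc2ccccc2)c(OCc2ccccc2)ccc1[C@H](O)[C@@H](OCc1ccccc1)[C@H](O)c1ccc(OCc2ccccc2)cc1 | intermediate
14 | (2R,3R,4S)-3,7,8-tris(benzyloxy)-2-[4-(benzyloxy)phenyl]-3,4-dihydro-2H-chromen-4-ol (2,3-cis-3,4-trans) | c1cc2c(c(OCc3ccccc3)c1OCc1ccccc1)O[C@H](c1ccc(OCc3ccccc3)cc1)[C@H](OCc1ccccc1)[C@H]2O | intermediate
15 | (2R,3R,4S)-3,7,8-tris(benzyloxy)-2-[4-(benzyloxy)phenyl]-6-bromo-3,4-dihydro-2H-chromen-4-ol | Brc1cc2c(c(OCc3ccccc3)c1OCc1ccccc1)O[C@H](c1ccc(OCc3ccccc3)cc1)[C@H](OCc1ccccc1)[C@H]2O | intermediate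
16 | tetramethylammonium diacetoxy(hydrido)borate ester of the C2 hydroxyl of 11 (not isolated) | C[N+](C)(C)C.CC(=O)O[BH-](OC(C)=O)O[C@H](c1ccc(OCc2ccccc2)cc1)[C@H](OCc1ccccc1)C(=O)c1ccc(OCc2ccccc2)c(OCc2ccccc2)c1F | intermediate
17 | (1R,2S,3R)-2-(benzyloxy)-1-[3,4-bis(benzyloxy)-2-fluorophenyl]-3-[4-(benzyloxy)phenyl]propane-1,3-diol (O2/O3 syn, O3/O4 anti) | Fc1c(OCc2ccccc2)c(OCc2ccccc2)ccc1[C@@H](O)[C@@H](OCc1ccccc1)[C@H](O)c1ccc(OCc2ccccc2)cc1 | intermediate
18 | (2R,3R,4R)-3,7,8-tris(benzyloxy)-2-[4-(benzyloxy)phenyl]-3,4-dihydro-2H-chromen-4-ol (all-cis) | c1cc2c(c(OCc3ccccc3)c1OCc1ccccc1)O[C@H](c1ccc(OCc3ccccc3)cc1)[C@H](OCc1ccccc1)[C@@H]2O | intermediate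
19 | (2R,3R,4R)-3,7,8-tris(benzyloxy)-2-[4-(benzyloxy)phenyl]-6-bromo-3,4-dihydro-2H-chromen-4-ol | Brc1cc2c(c(OCc3ccccc3)c1OCc1ccccc1)O[C@H](c1ccc(OCc3ccccc3)cc1)[C@H](OCc1ccccc1)[C@@H]2O | intermediate
20 | (2R,3R,4R)-3,7,8-tris(benzyloxy)-2-[4-(benzyloxy)phenyl]-6-(4,4,5,5-tetramethyl-1,3,2-dioxaborolan-2-yl)-3,4-dihydro-2H-chromen-4-ol (not isolated) | CC1(C)OB(OC1(C)C)c1cc2c(c(OCc3ccccc3)c1OCc1ccccc1)O[C@H](c1ccc(OCc3ccccc3)cc1)[C@H](OCc1ccccc1)[C@@H]2O | intermediate
21 | (2R,2'R,3R,3'R,4R,4'S)-3,3',7,7',8,8'-hexakis(benzyloxy)-2,2'-bis[4-(benzyloxy)phenyl]-3,3',4,4'-tetrahydro-2H,2'H-[6,6'-bichromene]-4,4'-diol | c1(-c2cc3c(c(OCc4ccccc4)c2OCc2ccccc2)O[C@H](c2ccc(OCc4ccccc4)cc2)[C@H](OCc2ccccc2)[C@@H]3O)cc2c(c(OCc3ccccc3)c1OCc1ccccc1)O[C@H](c1ccc(OCc3ccccc3)cc1)[C@H](OCc1ccccc1)[C@H]2O | intermediate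
22 | (2R,2'R,3R,3'R,4R,4'S)-2,2'-bis(4-hydroxyphenyl)-3,3',4,4'-tetrahydro-2H,2'H-[6,6'-bichromene]-3,3',4,4',7,7',8,8'-octol (CNP0121763.1) | Oc1ccc([C@H]2Oc3c(cc(-c4cc5c(c(O)c4O)O[C@H](c4ccc(O)cc4)[C@H](O)[C@H]5O)c(O)c3O)[C@@H](O)[C@H]2O)cc1 | target

**Totals.** Total step count: 13. Longest linear sequence: 9 steps (steps 2, 3, 4, 5, 9, 10, 11, 12, 13; the branch through steps 6, 7, 8 is equally long).

**Steps most likely to fail**

Step 7 (and its twin, step 10). The alkoxide may add too slowly to the electron-rich, ortho-alkoxy fluoroarene, so that the forcing temperature degrades the dialkoxide (benzyl ether cleavage, fragmentation) before ring closure. The fallback moves the closure of the same O1–C8a bond to the ketone oxidation level, where the ortho carbonyl activates fluoride displacement. It sets out from ketone 11. Cs2CO3 in MeCN at 0 °C to rt, kept cold and short to limit retro-aldol cleavage and C3 epimerisation, should give (2R,3S)-3,7,8-tris(benzyloxy)-2-[4-(benzyloxy)phenyl]-2,3-dihydro-4H-chromen-4-one F1. NaBH4 in THF/MeOH at −40 °C should add hydride anti to the quasi-axial 3-benzyloxy group and give the all-cis alcohol 18, so the route is rejoined there and steps 9 and 10 are bypassed as well. For the 3,4-trans series, a Mitsunobu inversion of 18 at C4 (4-nitrobenzoic acid, PPh3, DIAD, toluene, 0 °C) should give the 4-nitrobenzoate F2. K2CO3 in MeOH then releases 14, where the route is rejoined; an SN1 leak in the Mitsunobu step would also favour attack anti to the 3-benzyloxy group.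

Step 9. Internal hydride delivery to the deactivated, ortho-fluorinated, electron-rich aryl ketone may be slow, so that undirected reduction and acid-promoted ionisation of the alkoxybenzylic alcohols erode the anti selectivity. The fallback replaces 1,3-induction by 1,2-chelation control and sets out from 11. Silylation of the C2 hydroxyl (Et3SiCl, imidazole, CH2Cl2, 0 °C) gives the triethylsilyl ether F3. Zn(BH4)2 in Et2O at −30 °C, reducing through the five-membered zinc chelate of the ketone and the α-benzyloxy oxygen (Cram chelate model), should give the 3,4-anti alcohol F4. Bu4NF/AcOH in THF at 0 °C removes the silyl group and returns the route at 17.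

Step 12. Incomplete borylation would let 19 homocouple to the 4R,4'R diastereomer, which is hard to separate from 21, and the electron-rich ortho-alkoxy boronate may protodeboronate in the hot basic medium. The fallback makes and purifies the boron partner stoichiometrically and sets out from 19. n-BuLi (2.1 equiv, first forming the lithium alkoxide, then bromine–lithium exchange) in THF at −78 °C, then B(OiPr)3 and aqueous work-up, should give [(2R,3R,4R)-3,7,8-tris(benzyloxy)-2-[4-(benzyloxy)phenyl]-4-hydroxy-3,4-dihydro-2H-chromen-6-yl]boronic acid F5. A separate Suzuki–Miyaura coupling of purified F5 with 15 (Pd(OAc)2, SPhos, K3PO4, THF/H2O, 50 °C) returns the route at 21.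

**Further compounds**

F1 | step 7 | (2R,3S)-3,7,8-tris(benzyloxy)-2-[4-(benzyloxy)phenyl]-2,3-dihydro-4H-chromen-4-one | c1cc2c(c(OCc3ccccc3)c1OCc1ccccc1)O[C@H](c1ccc(OCc3ccccc3)cc1)[C@H](OCc1ccccc1)C2=O
F2 | step 7 | (2R,3S,4S)-3,7,8-tris(benzyloxy)-2-[4-(benzyloxy)phenyl]-3,4-dihydro-2H-chromen-4-yl 4-nitrobenzoate | c1cc2c(c(OCc3ccccc3)c1OCc1ccccc1)O[C@H](c1ccc(OCc3ccccc3)cc1)[C@H](OCc1ccccc1)[C@H]2OC(=O)c1ccc(cc1)[N+](=O)[O-]
F3 | step 9 | (2S,3R)-2-(benzyloxy)-1-[3,4-bis(benzyloxy)-2-fluorophenyl]-3-[4-(benzyloxy)phenyl]-3-[(triethylsilyl)oxy]propan-1-one | Fc1c(OCc2ccccc2)c(OCc2ccccc2)ccc1C(=O)[C@@H](OCc1ccccc1)[C@H](O[Si](CC)(CC)CC)c1ccc(OCc2ccccc2)cc1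
F4 | step 9 | (1R,2R,3R)-2-(benzyloxy)-1-[3,4-bis(benzyloxy)-2-fluorophenyl]-3-[4-(benzyloxy)phenyl]-3-[(triethylsilyl)oxy]propan-1-ol | Fc1c(OCc2ccccc2)c(OCc2ccccc2)ccc1[C@@H](O)[C@@H](OCc1ccccc1)[C@H](O[Si](CC)(CC)CC)c1ccc(OCc2ccccc2)cc1
F5 | step 12 | [(2R,3R,4R)-3,7,8-tris(benzyloxy)-2-[4-(benzyloxy)phenyl]-4-hydroxy-3,4-dihydro-2H-chromen-6-yl]boronic acid | OB(O)c1cc2c(c(OCc3ccccc3)c1OCc1ccccc1)O[C@H](c1ccc(OCc3ccccc3)cc1)[C@H](OCc1ccccc1)[C@@H]2O
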